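(The earlier runs and the new flask were computed with constants of no real substance, and the scatter is random.)

| setting | gamma | beta | flask |
|---|---|---|---|
| left-handed substrate | 0.025 M | 0.025 M | 0.025 M |
| right-handed substrate | 0.025 M | 0.025 M | 0.025 M |
| coupling partner | 0.028 M | 0.11 M | 0.0550 M |
| catalyst | 25 µM | 25 µM | 25 µM |
| remark | run made earlier | run made earlier |  |
| time |  |  | 30 h |

| run | time / h | left-handed substrate / % | left-handed product / % | right-handed product / % |
|---|---|---|---|---|
| gamma | 6.00 | 28.8 | 30.7 | 13.8 |
| gamma | 12.0 | 28.7 | 29.5 | 14.8 |
| gamma | 20.0 | 28.6 | 30.5 | 13.7 |
| gamma | 25.0 | 28.8 | 28.4 | 14.2 |
| gamma | 30.0 | 29.0 | 30.1 | 12.7 |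
| gamma | 40.0 | 28.4 | 28.9 | 12.9 |
| beta | 2.50 | 0.5 | 64.3 | 35.0 |
| beta | 8.00 | 1.1 | 64.0 | 35.7 |
| beta | 12.0 | 0.8 | 63.7 | 35.1 |
| beta | 20.0 | 0 | 63.8 | 33.6 |
| beta | 30.0 | 0.5 | 64.1 | 35.7 |
| beta | 40.0 | 0 | 64.5 | 35.1 |

(each reading ± 0.5 percentage points)

- catalyst is single-handed; left-handed substrate and right-handed substrate are mirror images of each other, charged as a racemate, each of them at the stated concentration
- the analysis behind the earlier runs scatters by 0.5 percentage points, standard deviation
- steps under discussion: coupling partner + catalyst + left-handed substrate -> catalyst + left-handed product; coupling partner + catalyst + right-handed substrate -> catalyst + right-handed product; left-handed substrate <-> right-handed substrate; coupling partner -> decomposed reagent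
- the reaction counts as stopped when no species that holds the left-handed substrate and right-handed substrate together changes by six tenths of a point or more over the second half of the time

- the state of affairs at 30 h: stopped, and by what, or still going (all of the left-handed substrate has reacted / forward and back rates have come level / the coupling partner has run out first / it is still moving / no working catalyst is left)
- share of the left-handed substrate and right-handed substrate together used up at 30 h
- left-handed product at 30 h, in percent of the left-handed substrate and right-handed substrate together charged
- right-handed product at 30 h, in percent of the left-handed substrate and right-handed substrate together charged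

Count every amount as a fraction of the racemate charge, and see first that coupling cannot account for the gamma run: it held 0.560 of coupling partner, yet its products stand flat at 0.434, less than that charge, while the beta run, with the same catalyst, has converted nearly all of its substrate by 2.50 h.

Read the gap as partner lost to decomposed reagent, which makes the partner the limiting reagent of the gamma run. Then carry one quantity, the break-even substrate: the standing share of substrate, both hands together, at which coupling and decomposition take the partner equally, read from the gamma run as 0.222. Reckon it on the assumption that both steps are first order in partner, so that a unit converted costs one unit of partner plus break-even over the standing share, and a run's bill is its conversion plus break-even times the natural logarithm of one over the unconverted share.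

Set this flask beside the gamma run: it has the same substrate and catalyst, but 1.10 of partner, twice the gamma charge. Replace the falling substrate by its midpoint, and my reckoning gives a conversion of 0.802. Check that against the whole curve, whose bill there is 1.16, more than the charge, and take the excess back at the end price of 2.12, which leaves 0.773. The last unit costs 1.98 in this flask against 1.39 in the gamma run, so conversion grows by a factor of 1.78, less than the partner's 1.96.

The forecast says the coupling partner has run out first, with 78% converted, 52% left-handed and 26% right-handed product, its split resting on the view that “racemisation lags at high partner”; its conversion stands 0.70 percentage points above mine.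

    coupling partner + catalyst + left-handed substrate → catalyst + left-handed product (k = 9440 M⁻² s⁻¹)
    coupling partner + catalyst + right-handed substrate → catalyst + right-handed product (k = 4110 M⁻² s⁻¹)
    left-handed substrate ⇌ right-handed substrate (k = 0.0130 s⁻¹)
    coupling partner → decomposed reagent (k = 0.00192 s⁻¹)

The flask ends in this state: the coupling partner has run out first, with 76.5% converted, 51.6% left-handed and 24.9% right-handed product. Its coupling partner stands at 0% of its charge at 30.0 h. At that conversion the break-even substrate of 0.222 makes the flask's bill 1.09 against the 1.10 charged. The neighbour flask with 0.022 M of coupling partner was charged 0.440, and its bill, with the same break-even substrate, comes to 0.438 at its conversion of 34.4%.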